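**Retrosynthetic overview**
1. 10 ⇐ 9: the C7=C8 alkene is unmasked last, by regioselective loss of water from the 8α tertiary alcohol (proposed confined-acid E1).
2. 9 ⇐ 8: the key step is a C–O bond formation, α-face OsO4 syn-dihydroxylation of a Δ2 alkene, which makes C2–O and C3–O and both ring A stereocentres; 8 comes from a 3β-alcohol by elimination.
3. The C3 oxygen is placed on unfunctionalised ring A in the first step by enzymatic C–H hydroxylation of sclareol.
4. Side chain: vinyl carbinol → C13 methyl ketone (oxidative trimming) → E-enoate (HWE, C13=C14) → 13S by ligand-controlled copper hydride 1,4-reduction.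
5. Rings: no ring is formed; ring A and ring B, with C5, C9, C10 and the C8 oxygen, are taken intact from (−)-sclareol.

Assumption: the ligand antipode written in step 4 is taken to be the one that puts hydride on the Re face of C13 of the E-enoate; this is checked on the first run and the mirror-image ligand is used if the sense is opposite.

**Step 1**
Reactants: 1 (−)-sclareol, (13R)-labd-14-ene-8α,13-diol
Product: 2 3β-hydroxysclareol, (13R)-labd-14-ene-3β,8α,13-triol
Conditions: cytochrome P450 BM3 variant engineered for C3 hydroxylation of sclareol + phosphite dehydrogenase (clarified E. coli lysate), NADP+ (cat.), Na2HPO3, air, KPi buffer pH 8.0, 5% EtOH, 25 °C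
Reagents that add atoms: dioxygen, O=O
Why: Biocatalytic C–H hydroxylation (P450 oxygen rebound), reported for this substrate as far as I recall; the enzyme pocket presents the equatorial 3β-H to the iron-oxo and rebound with retention sets C3 as 3β-OH, while the vinyl group and the tertiary alcohols are untouched.

**Step 2**
Reactants: 2 3β-hydroxysclareol
Product: 4 3β,8α-dihydroxy-14,15-dinorlabdan-13-one, via pentol 3 (not isolated)
Conditions: OsO4 (2 mol%), NaIO4 (4 equiv), 2,6-lutidine, 1,4-dioxane/H2O 3:1, rt
Reagents that add atoms: none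
Why: Lemieux–Johnson oxidation: dihydroxylation of the only alkene gives the 13,14,15-triol unit of 3, and periodate then cuts both C13–C14 and C14–C15 so that C13 keeps its own oxygen as the methyl ketone; the isolated alcohols at C3 and C8 are inert to periodate and no ring stereocentre is touched.

**Step 3**
Reactants: 4 3β,8α-dihydroxy-14,15-dinorlabdan-13-one; 5 trimethyl phosphonoacetate
Product: 6 methyl (13E)-3β,8α-dihydroxylabd-13-en-15-oate
Conditions: 5 (3 equiv) premixed with NaH (3 equiv), THF, 0 → 50 °C; minor Z isomer (expected about 1 part in 6) removed on silica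
Reagents that add atoms: none
Why: Horner–Wadsworth–Emmons olefination of the methyl ketone; the ester ends up trans to the larger C12 chain (E), and the phosphonate anion is too weak a base to deprotonate the free alcohols, so intramolecular oxa-Michael addition of the C8 oxygen is not triggered.

**Step 4**
Reactants: 6 methyl (13E)-3β,8α-dihydroxylabd-13-en-15-oate
Product: 7 methyl (13S)-3β,8α-dihydroxylabdan-15-oate
Conditions: Cu(OAc)2·H2O (5 mol%), (R)-DTBM-SEGPHOS (5.5 mol%), (EtO)2MeSiH (4 equiv), t-BuOH (2 equiv), toluene, 0 °C → rt; NH4F, MeOH work-up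
Reagents that add atoms: none
Why: Ligand-controlled copper hydride 1,4-reduction of a β,β-disubstituted enoate (Buchwald–Lipshutz type asymmetric conjugate reduction): the chiral L*CuH delivers hydride to the Re face of C13 of the geometrically pure E-enoate, giving 13S under catalyst control far from the decalin; t-BuOH protonates C14 and the alcohols are not reduced.

**Step 5**
Reactants: 7 methyl (13S)-3β,8α-dihydroxylabdan-15-oate
Product: 8 methyl (13S)-8α-hydroxylabd-2-en-15-oate
Conditions: PPh3 (2 equiv), DIAD (2 equiv), 3,3-dimethylglutarimide (1.5 equiv), THF, 0 °C → rt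
Reagents that add atoms: none
Why: Mitsunobu-type dehydration, the known outcome for 4,4-dimethyl-3β-ols of triterpenoid ring A: PPh3/DIAD activates only the secondary 3β-oxygen (the tertiary 8α-OH does not react), substitution at the neopentyl C3 is blocked, and because C4 is quaternary elimination can only give the Δ2 alkene; no stereocentre is made.

**Step 6**
Reactants: 8 methyl (13S)-8α-hydroxylabd-2-en-15-oate
Product: 9 methyl (13S)-2α,3α,8α-trihydroxylabdan-15-oate
Conditions: OsO4 (5 mol%), NMO (2 equiv), acetone/H2O 5:1, rt
Reagents that add atoms: N-methylmorpholine N-oxide, C[N+]1([O-])CCOCC1; water, O (both oxygens are passed on through catalytic osmium tetroxide, O=[Os](=O)(=O)=O)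
Why: Upjohn syn-dihydroxylation: the [3+2] addition of OsO4 takes the α face of ring A because the β face is covered by the axial C10 methyl and the 4β-methyl, which sets C2 and C3 together as the cis 2α,3α-diol (the known result for Δ2 alkenes of 4,4-dimethyl trans-decalins); there is no other alkene in 8.

**Step 7**
Reactants: 9 methyl (13S)-2α,3α,8α-trihydroxylabdan-15-oate
Product: 10 methyl (13S)-2α,3α-dihydroxylabd-7-en-15-oate (target)
Conditions: IDPi (imidodiphosphorimidate Brønsted acid built from two (S)-3,3′-bis[3,5-bis(trifluoromethyl)phenyl]-BINOL units, N-triflyl; 5 mol%), (CF3)2CHOH/CH2Cl2 1:4, 4 Å MS, −30 °C; Et3N quench at full conversion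
Reagents that add atoms: none
Why: Proposed new method: confined-acid-controlled regioselective E1 dehydration. The strong IDPi acid in the ionising fluoroalcohol protonates only the tertiary 8α-OH (the secondary diol and the ester do not ionise), water leaves, and the C8 cation is held as a contact ion pair in the chiral anion cavity. The anion is the only base present; sitting on the open α side it reaches the axial H-7α, which is already parallel to the empty p orbital, whereas H-9α is buried between C10 and the C11 chain and loss of a C17 hydrogen would give the less stable exocyclic alkene. Proton loss therefore gives the trisubstituted C7=C8 bond before hydride or methyl shifts start, and both catalyst antipodes are screened for the matched pocket. The closest known reaction types are Brønsted-acid E1 dehydration of 8α-hydroxy labdanes and drimanes (which gives Δ7/Δ8/Δ8(17) mixtures) and IDPi-catalysed cationic polyene cyclisations that pass through this same kind of decalin C8 cation; what is new is using the confined counter-anion as the site-selective base for the terminating deprotonation.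

**Compound list**
1 | (−)-sclareol, (13R)-labd-14-ene-8α,13-diol | C=C[C@](C)(O)CC[C@H]1[C@](C)(O)CC[C@H]2C(C)(C)CCC[C@]12C | starting material
2 | 3β-hydroxysclareol, (13R)-labd-14-ene-3β,8α,13-triol | C=C[C@](C)(O)CC[C@H]1[C@](C)(O)CC[C@H]2C(C)(C)[C@@H](O)CC[C@]12C | intermediate
3 | (13R)-labdane-3β,8α,13,14,15-pentol (C14 epimers; not isolated) | OCC(O)[C@](C)(O)CC[C@H]1[C@](C)(O)CC[C@H]2C(C)(C)[C@@H](O)CC[C@]12C | intermediate
4 | 3β,8α-dihydroxy-14,15-dinorlabdan-13-one (in equilibrium with its 8,13-hemiketal) | CC(=O)CC[C@H]1[C@](C)(O)CC[C@H]2C(C)(C)[C@@H](O)CC[C@]12C | intermediate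
5 | trimethyl phosphonoacetate | COC(=O)CP(=O)(OC)OC | starting material
6 | methyl (13E)-3β,8α-dihydroxylabd-13-en-15-oate | COC(=O)/C=C(\C)CC[C@H]1[C@](C)(O)CC[C@H]2C(C)(C)[C@@H](O)CC[C@]12C | intermediate
7 | methyl (13S)-3β,8α-dihydroxylabdan-15-oate | COC(=O)C[C@@H](C)CC[C@H]1[C@](C)(O)CC[C@H]2C(C)(C)[C@@H](O)CC[C@]12C | intermediate
8 | methyl (13S)-8α-hydroxylabd-2-en-15-oate | COC(=O)C[C@@H](C)CC[C@H]1[C@](C)(O)CC[C@H]2C(C)(C)C=CC[C@]12C | intermediate
9 | methyl (13S)-2α,3α,8α-trihydroxylabdan-15-oate | COC(=O)C[C@@H](C)CC[C@H]1[C@](C)(O)CC[C@H]2C(C)(C)[C@H](O)[C@H](O)C[C@]12C | intermediate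
10 | methyl (13S)-2α,3α-dihydroxylabd-7-en-15-oate | COC(=O)C[C@@H](C)CC[C@H]1C(C)=CC[C@H]2C(C)(C)[C@H](O)[C@H](O)C[C@]12C | target

**Total step count:** 7. **Longest linear sequence:** 7 steps (1 → 10).

**Steps most likely to fail**

Step 7 (the proposed new dehydration). The risks are a mixture of Δ7, Δ8 and Δ8(17) alkenes, re-protonation of the product with drift to the tetrasubstituted alkene, and hydride or methyl shifts from the C8 cation. The fallback uses known chemistry and sets out from 9. SOCl2/pyridine in CH2Cl2 at −78 °C converts the cis-diol into its cyclic sulfite and eliminates the activated equatorial 8α-oxygen through the only antiperiplanar hydrogens (those of C17), giving methyl (13S)-2α,3α-(sulfinyldioxy)labd-8(17)-en-15-oate F1. K2CO3 in MeOH removes the sulfite to give methyl (13S)-2α,3α-dihydroxylabd-8(17)-en-15-oate F2. Hydrogen-atom-transfer isomerisation with Co(salen)Cl (salen = N,N′-bis(3,5-di-tert-butylsalicylidene)-1,2-cyclohexanediamine dianion; cat.) and PhSiH3 (cat.) in benzene at rt then moves the exocyclic alkene into ring B toward the less hindered C7 (away from the crowded C9), coming back to the route at 10.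

Step 5 (Mitsunobu-type dehydration). The hindered neopentyl 3β-alcohol may react slowly, give hydrazide adducts, or suffer ring A contraction. The fallback sets out from 7. Dess–Martin periodinane oxidises only the secondary alcohol to methyl (13S)-8α-hydroxy-3-oxolabdan-15-oate F3. KN(SiMe3)2 (2.2 equiv) and PhNTf2 in THF at −78 °C enolise the ketone toward C2, its only enolisable side, and give methyl (13S)-8α-hydroxy-3-(trifluoromethanesulfonyloxy)labd-2-en-15-oate F4. Pd(OAc)2/PPh3 with HCO2H and n-Bu3N in DMF at 60 °C reduces the enol triflate to the alkene, coming back to the route at 8.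

Step 4 (copper hydride reduction). The ratio at C13 depends on the E purity of 6 and on the ligand match, and the free hydroxyls consume silane. The fallback changes to hydroxyl-directed hydrogenation and sets out from 6. i-Bu2AlH in toluene at −78 °C gives (13E)-labd-13-ene-3β,8α,15-triol F5. Ru(OAc)2[(R)-BINAP] under H2 (100 atm) in MeOH gives (13S)-labdane-3β,8α,15-triol F6; the sense follows the geraniol to citronellol precedent, in which the S ligand gives the R centre from the E allylic alcohol. TEMPO (cat.)/PhI(OAc)2 in MeCN/H2O oxidises only the primary alcohol to (13S)-3β,8α-dihydroxylabdan-15-oic acid F7, and TMSCHN2 in MeOH/toluene gives the methyl ester, coming back to the route at 7.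

**Further compounds**
F1 | step 7 | methyl (13S)-2α,3α-(sulfinyldioxy)labd-8(17)-en-15-oate (sulfur epimers) | COC(=O)C[C@@H](C)CC[C@H]1C(=C)CC[C@H]2C(C)(C)[C@@H]3OS(=O)O[C@@H]3C[C@]12C
F2 | step 7 | methyl (13S)-2α,3α-dihydroxylabd-8(17)-en-15-oate | COC(=O)C[C@@H](C)CC[C@H]1C(=C)CC[C@H]2C(C)(C)[C@H](O)[C@H](O)C[C@]12C
F3 | step 5 | methyl (13S)-8α-hydroxy-3-oxolabdan-15-oate | COC(=O)C[C@@H](C)CC[C@H]1[C@](C)(O)CC[C@H]2C(C)(C)C(=O)CC[C@]12C
F4 | step 5 | methyl (13S)-8α-hydroxy-3-(trifluoromethanesulfonyloxy)labd-2-en-15-oate | COC(=O)C[C@@H](C)CC[C@H]1[C@](C)(O)CC[C@H]2C(C)(C)C(OS(=O)(=O)C(F)(F)F)=CC[C@]12C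
F5 | step 4 | (13E)-labd-13-ene-3β,8α,15-triol | OC/C=C(\C)CC[C@H]1[C@](C)(O)CC[C@H]2C(C)(C)[C@@H](O)CC[C@]12C
F6 | step 4 | (13S)-labdane-3β,8α,15-triol | OCC[C@@H](C)CC[C@H]1[C@](C)(O)CC[C@H]2C(C)(C)[C@@H](O)CC[C@]12C
F7 | step 4 | (13S)-3β,8α-dihydroxylabdan-15-oic acid | OC(=O)C[C@@H](C)CC[C@H]1[C@](C)(O)CC[C@H]2C(C)(C)[C@@H](O)CC[C@]12C
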